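## The problem

Rings are lettered A to G along the chain. In each ring, C1 is the carbon bonded to the ether oxygen that leads toward ring A (in ring A, its only ether carbon).

- The target is a linear chain of seven benzene rings joined only by six diaryl ether oxygens and carrying eighteen free hydroxyls. Ring A is 2,4,6-trihydroxyphenoxy; rings B and F are ethers at C1 and C4 with hydroxyls at C3 and C5; rings C and E are pentaoxygenated with ether oxygens on the adjacent carbons C1 and C6; ring D has ethers at C1 and C5 and hydroxyls at C3 and C4; ring G is 3,4,5-trihydroxyphenoxy.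
- There is no stereocentre and no fused ring, and the ether bonds rotate freely. The task is therefore purely regiochemical: six C–O bonds, each at one defined oxygen among up to five on a ring, with no stereochemical element available to control another.
- Five of the six ether bonds (A–B, B–C, C–D, E–F, F–G) end on a carbon flanked by two oxygen substituents; only the D–E bond does not.
- Every ring is electron-rich, so none accepts a phenoxide without an activating group, and copper couplings of such hindered, electron-rich partners are unreliable.
- The free polyphenol contains pyrogallol- and phloroglucinol-type rings that autoxidise readily, especially in base. All hydroxyls must stay masked until the last step and be released under acidic, non-oxidising conditions.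
- The enabling feature: rings C, D and G each carry a hydroxyl at C4, para to the ether carbon C1 (in ring D also ortho to the second ether carbon C5). A formyl group at C4 activates fluoride displacement at exactly these carbons and can afterwards be oxidised to the hydroxyl. In rings B and F the two ether carbons are para to each other, so there the formyl carbon becomes the next ether oxygen.
- The C6 oxygen of rings C and E is meta to C4 and cannot come from this logic; it has to be placed on the monomers.

## Retrosynthesis

**28 from 27.** The fifteen O–CH3 bonds of heptamer triphenol 27 are cut last. Methyl is preferred to benzyl or silyl because it survives carbonate in hot DMSO, peracid and aqueous acid, and is small enough not to add to the crowding around the ether carbons. The forward reaction must cleave only alkyl–oxygen bonds and leave the six diaryl ethers intact.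

**27 from 25 (key disconnection).** The three C4–OH bonds on rings C, D and G are traced back to the formyl groups of heptamer trialdehyde 25. Making these three oxygens methoxy groups from the start would leave rings C, D and G without any activating group for ether formation. The forward reaction has to insert oxygen between ring and formyl carbon at three sites at once, with aryl rather than hydride migration.

**25 from 14 and 24.** The ring D C5–O bond is cut, dividing the heptamer into tetramer fluoride 14 (rings A to D) and trimer phenol 24 (rings E to G). This bond is chosen for the union because the ring E phenoxide is the least hindered in the molecule (one ortho hydrogen) and can be paired with the most demanding electrophile, a fluoride ortho to formyl on a ring that already carries an aryloxy group. Cutting C–D last instead would pair the most hindered phenoxide with that same electrophile.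

**14 from 11 and 13; 13 from 12.** The ring D C1–O bond is cut. Ring D becomes the linchpin 2,4-difluoro-6-methoxybenzaldehyde 13, made by methylating the commercial phenol 12. The forward reaction needs the hindered ring C phenoxide of trimer 11 to take the para fluoride and leave the ortho fluoride for the next step.

**11 from 5 and 9; 9 from 2; 5 from 1 and 2.** Cutting the ring C C1–O bond gives dimer phenol 5 and a ring C monomer that must carry fluoride para to formyl and a masked oxygen at the future C6. This is MOM ether 9, unmasked after coupling (10 to 11). The extra oxygen of 9 is introduced on 4-fluoro-2,6-dimethoxybenzaldehyde 2 by bromination (6) and borylation–oxidation (8); the two open ring positions of 2 are equivalent, so there is no regiochemical choice. Dimer 5 comes from 2,4,6-trimethoxyphenol 1 and 2 through aldehyde 3 by an interim Dakin oxidation that turns the ring B formyl into the ring B nucleophile.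

**24 from 2 (twice) and 19; 19 from 15.** Cutting the F–G and E–F ethers returns 24 through MOM ether 23, phenol 22 and aldehyde 20 to two molecules of 2 and the ring E monomer 19. Phenol 19 is a 3,4,5-trimethoxycatechol with its less hindered oxygen masked as MOM. It comes from 3,4,5-trimethoxyphenol 15 through MOM ether 16, whose MOM group is both protecting group and ortho director; again the two ring hydrogens are equivalent.

## Roads not taken

**Alternative 1:** Ring E is not bought but built, by cutting its C1–C6 bond. Heating a racemic squarate-derived cyclobutenone A2 (aryloxy group = the F–G dimer, plus a 1-methoxyvinyl group on the sp3 carbon) would open it to a vinylketene; six-electron electrocyclisation and tautomerisation would give the E–F–G trimer phenol A1.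
- Merits: the pentaoxygenated ring arrives with its free hydroxyl exactly at the carbon that must join ring D and all other oxygens already differentiated; no protecting group is needed on ring E; the key step is thermal and reagent-free.
- Weak points: A2 needs a hindered phenoxide attached to the squarate core, a regioselective addition of the vinyl metal to one of two different carbonyls, and O-methylation of a tertiary alkoxide. The sequence solves one of the two pentaoxygenated rings only; ring C would need a second ring construction. A1 has no formyl group, so the F–G ether and all later ethers need another source of activation.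
- Comparison: for ring E alone this road is the more elegant one. The chosen plan sets against it that 19 is reached from 15 in two routine steps and that one reaction pair (fluoride displacement, Dakin oxidation) builds every ether bond. A1 is the same compound as intermediate F8 of the staged fallback below, so the ring expansion could feed that fallback.

**Alternative 2:** Ring A is built last by cutting two of its C–C bonds. Under NaOMe the enolate of dimethyl 3-oxoglutarate A5 would be acylated twice by the ester groups of the hexamer-bearing aryloxymalonate A4, closing ring A as the dimethyl isophthalate A3. Saponification, double decarboxylation and demethylation would follow.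
- Merits: the phloroglucinol pattern of ring A is fixed by construction; the oxidation-prone phenoxide of 1 is never used.
- Weak points: the A–B ether is the easiest bond in the molecule (step 1 here, two commercial monomers), so a ring synthesis plus two ester removals is spent on the least difficult junction. The malonate C–H of A4 is acidic, and deprotonation under methoxide makes its esters poor acylating agents. The reaction must be run on the complete B-to-G hexamer, whose five other ethers still need their own solution.
- Comparison: it is better only in avoiding one hindered displacement. The chosen plan makes that same bond in one step on cheap material and keeps precious late intermediates away from strongly basic condensation conditions.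

**Alternative 3:** Both ether bonds at ring B are cut. The cyclopentadienylruthenium hexafluorophosphate complex A7 of 2,5-dichloro-1,3-dimethoxybenzene (divalent ruthenium) would react in one pot first with the phenoxide of 1 at the unhindered chloride and then with the phenoxide of the C-to-G pentamer A8 at the chloride between the two methoxy groups, giving the ruthenium complex A6 of the permethylated heptamer. Decomplexation and demethylation would finish.
- Merits: a convergent 1 + 1 + 5 union; π-complexation makes an electron-rich chloroarene electrophilic under mild conditions; ring B needs no formyl group and no interim oxidation; the heptamer is never exposed to peracid.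
- Weak points: ruthenium is stoichiometric and must be removed by photolysis or ligand exchange. The second displacement pairs the most hindered carbon with the largest nucleophile on a ring already deactivated by the first aryloxy group. The metal can migrate to other electron-rich rings. A8 still contains rings C, D and E, so the main regiochemical problems remain.
- Comparison: this road is better in convergence and avoids the triple oxidation. The chosen plan sets against it metal-free, inexpensive reagents, no decomplexation, and a single logic that also delivers the hydroxyls of rings C, D and G.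

Key step: step 17

Assumption: the target has no stereocentre and its diaryl ether bonds rotate freely, so no structure in this route needs a stereodescriptor.

## Route

Step 1
Reactants: 1 2,4,6-trimethoxyphenol; 2 4-fluoro-2,6-dimethoxybenzaldehyde
Product: 3 2,6-dimethoxy-4-(2,4,6-trimethoxyphenoxy)benzaldehyde (A–B aldehyde)
Conditions: K2CO3, DMSO, 100 °C, argon
Reagents that add atoms: none
Why: Nucleophilic aromatic substitution by addition–elimination; the fluoride of 2 is para to the formyl group, which stabilises the Meisenheimer intermediate, and the di-ortho-substituted phenoxide still attacks because its oxygen projects away from the ring. DMSO is used instead of DMF so that no dimethylamine can compete for the activated fluoride.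

Step 2
Reactants: 3 A–B aldehyde
Product: 5 2,6-dimethoxy-4-(2,4,6-trimethoxyphenoxy)phenol (A–B phenol), via aryl formate 4 (not isolated)
Conditions: mCPBA, CH2Cl2, 0 °C to rt; aq. Na2S2O3/NaHCO3 wash; then K2CO3 (cat.), MeOH, rt
Reagents that add atoms: meta-chloroperoxybenzoic acid (mCPBA), OOC(=O)c1cccc(Cl)c1
Why: Dakin-type Baeyer–Villiger oxidation; the peracid adduct of the aldehyde rearranges with aryl migration because the migrating carbon has two ortho methoxy donors and a para aryloxy donor, and the formate is methanolysed to the phenol.

Step 3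
Reactants: 2 4-fluoro-2,6-dimethoxybenzaldehyde
Product: 6 3-bromo-4-fluoro-2,6-dimethoxybenzaldehyde
Conditions: NBS (1.0 equiv), MeCN, 0 °C to rt
Reagents that add atoms: N-bromosuccinimide (NBS), O=C1CCC(=O)N1Br
Why: Electrophilic aromatic bromination; the two free positions of 2 are equivalent, each ortho and para to a methoxy group and meta to the formyl group, so one equivalent of NBS should give a single monobromide.

Step 4
Reactants: 6 3-bromo-4-fluoro-2,6-dimethoxybenzaldehyde
Product: 8 4-fluoro-3-hydroxy-2,6-dimethoxybenzaldehyde, via pinacol boronate 7 (not isolated)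
Conditions: B2pin2, Pd(dppf)Cl2 (cat.), KOAc, 1,4-dioxane, 90 °C; then NMO, 60 °C; aq. NH4Cl work-up
Reagents that add atoms: bis(pinacolato)diboron, CC1(C)OB(OC1(C)C)B1OC(C)(C)C(C)(C)O1 (boron group of 7); N-methylmorpholine N-oxide (NMO), C[N+]1([O-])CCOCC1 (hydroxyl oxygen of 8)
Why: Miyaura borylation (oxidative addition of zerovalent palladium into the C–Br bond, acetate-assisted transmetalation) followed by ipso-oxidation of the aryl boronate by the amine N-oxide through a boron-to-oxygen aryl shift. The N-oxide is chosen because it leaves the formyl group and the activated C–F bond alone, where alkaline peroxide could attack both.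

Step 5
Reactants: 8 4-fluoro-3-hydroxy-2,6-dimethoxybenzaldehyde
Product: 9 4-fluoro-2,6-dimethoxy-3-(methoxymethoxy)benzaldehyde (ring C monomer)
Conditions: MOMCl, iPr2NEt, CH2Cl2, 0 °C to rt
Reagents that add atoms: chloromethyl methyl ether (MOMCl), COCCl
Why: O-alkylation of the phenol to its methoxymethyl ether; masking prevents the phenoxide from deactivating the ring and from attacking the fluoride of a second molecule, and the acetal survives carbonate in hot DMSO.

Step 6
Reactants: 5 A–B phenol; 9 ring C monomer
Product: 10 4-[2,6-dimethoxy-4-(2,4,6-trimethoxyphenoxy)phenoxy]-2,6-dimethoxy-3-(methoxymethoxy)benzaldehyde (A–B–C aldehyde MOM ether)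
Conditions: Cs2CO3, DMSO, 100 °C, argon
Reagents that add atoms: none
Why: Nucleophilic aromatic substitution at the fluoride para to formyl. The MOM-oxy group next to the fluoride is twisted out of the ring plane by its two ortho neighbours, so it acts mainly as an inductive acceptor and does not cancel the activation; the caesium phenoxide in DMSO provides the most reactive nucleophile for this hindered pairing.

Step 7
Reactants: 10 A–B–C aldehyde MOM ether
Product: 11 4-[2,6-dimethoxy-4-(2,4,6-trimethoxyphenoxy)phenoxy]-3-hydroxy-2,6-dimethoxybenzaldehyde (A–B–C hydroxy aldehyde)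
Conditions: 3 M aq. HCl, THF, 50 °C
Reagents that add atoms: none
Why: Acid hydrolysis of the MOM acetal through an oxocarbenium ion; methyl aryl ethers, diaryl ethers and the formyl group are stable to dilute aqueous acid.

Step 8
Reactants: 12 2,4-difluoro-6-hydroxybenzaldehyde
Product: 13 2,4-difluoro-6-methoxybenzaldehyde (ring D linchpin)
Conditions: MeI, K2CO3, acetone, rt
Reagents that add atoms: iodomethane, CI
Why: Williamson O-methylation; it removes the phenoxide that would otherwise deactivate both fluorides, and installs the methyl ether that ring D carries to the end.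

Step 9
Reactants: 11 A–B–C hydroxy aldehyde; 13 ring D linchpin (2 equiv)
Product: 14 4-{6-[2,6-dimethoxy-4-(2,4,6-trimethoxyphenoxy)phenoxy]-3-formyl-2,4-dimethoxyphenoxy}-2-fluoro-6-methoxybenzaldehyde (A–B–C–D tetramer, fluoride ortho to the ring D formyl)
Conditions: K2CO3, DMSO, 60 °C, argon
Reagents that add atoms: none
Why: Nucleophilic aromatic substitution at the para fluoride, which is flanked by two hydrogens, whereas the ortho fluoride sits beside the formyl group and is shielded from a di-ortho-substituted phenoxide. Excess 13 and the donor effect of the first aryloxy group on the product should suppress a second substitution.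

Step 10
Reactants: 15 3,4,5-trimethoxyphenol
Product: 16 1,2,3-trimethoxy-5-(methoxymethoxy)benzene
Conditions: MOMCl, iPr2NEt, CH2Cl2, 0 °C to rt
Reagents that add atoms: chloromethyl methyl ether (MOMCl), COCCl
Why: O-alkylation to the MOM ether, which protects the oxygen that will later join ring D and serves as the directing group of the next step.

Step 11
Reactants: 16 1,2,3-trimethoxy-5-(methoxymethoxy)benzene
Product: 19 2,3,4-trimethoxy-6-(methoxymethoxy)phenol (ring E monomer), via aryllithium 17 (not isolated), via dimethyl arylboronate 18 (not isolated)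
Conditions: n-BuLi, TMEDA, THF, 0 °C; B(OMe)3, −78 °C to rt; 30% aq. H2O2, 0 °C to rt
Reagents that add atoms: n-butyllithium, [Li]CCCC (lithium of 17); trimethyl borate, COB(OC)OC (boron group of 18); hydrogen peroxide, OO (hydroxyl oxygen of 19)
Why: Directed ortho-metalation, borate trapping and peroxide oxidation (boron-to-oxygen aryl shift). The two ring hydrogens of 16 are equivalent and each lies between the MOM-oxy and a methoxy director, so only one aryllithium can form.

Step 12
Reactants: 19 ring E monomer; 2 4-fluoro-2,6-dimethoxybenzaldehyde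
Product: 20 2,6-dimethoxy-4-[2,3,4-trimethoxy-6-(methoxymethoxy)phenoxy]benzaldehyde (E–F aldehyde)
Conditions: Cs2CO3, DMSO, 100 °C, argon
Reagents that add atoms: none
Why: Nucleophilic aromatic substitution of the fluoride para to formyl by the phenoxide flanked by MOM-oxy and methoxy; the same reaction type as step 1.

Step 13
Reactants: 20 E–F aldehyde
Product: 22 2,6-dimethoxy-4-[2,3,4-trimethoxy-6-(methoxymethoxy)phenoxy]phenol (E–F phenol), via aryl formate 21 (not isolated)
Conditions: mCPBA, NaHCO3, CH2Cl2, 0 °C to rt; aq. Na2S2O3 wash; then K2CO3 (cat.), MeOH, rt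
Reagents that add atoms: meta-chloroperoxybenzoic acid (mCPBA), OOC(=O)c1cccc(Cl)c1
Why: Dakin-type Baeyer–Villiger oxidation with aryl migration favoured by two ortho methoxy groups and a para aryloxy group; the bicarbonate buffer keeps the MOM acetal intact.

Step 14
Reactants: 22 E–F phenol; 2 4-fluoro-2,6-dimethoxybenzaldehyde
Product: 23 4-{2,6-dimethoxy-4-[2,3,4-trimethoxy-6-(methoxymethoxy)phenoxy]phenoxy}-2,6-dimethoxybenzaldehyde (E–F–G aldehyde MOM ether)
Conditions: Cs2CO3, DMSO, 100 °C, argon
Reagents that add atoms: none
Why: Nucleophilic aromatic substitution of the fluoride para to formyl; the former formyl carbon of ring F is now the nucleophilic oxygen, and the new formyl group stays on ring G for the key step.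

Step 15
Reactants: 23 E–F–G aldehyde MOM ether
Product: 24 4-[4-(6-hydroxy-2,3,4-trimethoxyphenoxy)-2,6-dimethoxyphenoxy]-2,6-dimethoxybenzaldehyde (E–F–G hydroxy aldehyde)
Conditions: 3 M aq. HCl, THF, 50 °C
Reagents that add atoms: none
Why: Acid hydrolysis of the MOM acetal, as in step 7, releases the ring E hydroxyl without touching the formyl group or the ethers.

Step 16
Reactants: 14 A–B–C–D tetramer fluoride; 24 E–F–G hydroxy aldehyde
Product: 25 heptamer trialdehyde (formyl at C4 of rings C, D and G; fifteen methyl ethers)
Conditions: Cs2CO3, DMSO, 110 °C, argon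
Reagents that add atoms: none
Why: Nucleophilic aromatic substitution of the fluoride ortho to the ring D formyl group, whose carbonyl oxygen takes up the charge of the Meisenheimer intermediate. The nucleophile is the least hindered phenoxide of the route, only one fluoride remains, and fluoride should leave far faster than the aryloxy groups para to the three formyl groups.

Step 17
Reactants: 25 heptamer trialdehyde
Product: 27 heptamer triphenol (free hydroxyl at C4 of rings C, D and G; fifteen methyl ethers), via heptamer tris-formate 26 (not isolated)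
Conditions: mCPBA (1.3 equiv per formyl), CH2Cl2, 0 °C to rt; aq. Na2S2O3/NaHCO3 wash; then K2CO3 (cat.), degassed MeOH, 0 °C to rt, argon
Reagents that add atoms: meta-chloroperoxybenzoic acid (mCPBA), OOC(=O)c1cccc(Cl)c1
Why: Each formyl carbonyl adds the peracid to a tetrahedral adduct, the aryl group migrates from carbon to the proximal peroxide oxygen with loss of 3-chlorobenzoate, and carbonate-catalysed methanolysis of the three aryl formates releases the phenols. The closest known reaction type is the Dakin or Baeyer–Villiger oxidation of alkoxybenzaldehydes to phenols, already used in steps 2 and 13 and here run at three sites of one molecule. No ring closes and no stereocentre forms; three aryl carbon–oxygen bonds are made at C4 of rings C, D and G. The step needs aryl migration over hydride migration, which would give carboxylic acids; this is secured because every migrating carbon has two ortho oxygen donors (two methoxy groups in rings C and G, methoxy and aryloxy in ring D) and a para aryloxy donor. It also needs the aldehydes to react before the electron-rich rings are oxidised, so the peracid is dosed per formyl group at 0 °C and destroyed with thiosulfate before base is added. The formates shield the new phenols from the oxidant until it is gone, and methanolysis under argon avoids autoxidation of the released phenols.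

Step 18
Reactants: 27 heptamer triphenol
Product: 28 CNP0130704.0 (octadecahydroxy heptamer, target)
Conditions: BBr3 (excess), CH2Cl2, −78 °C to rt; then H2O, 0 °C, argon
Reagents that add atoms: none
Why: Lewis acid-mediated ether cleavage; BBr3 binds each methoxy oxygen and bromide attacks the methyl carbon, giving bromomethane and aryl borates that hydrolyse on quenching. Diaryl ether oxygens offer no sp3 carbon for attack, and the acidic, non-oxidising medium suits the air-sensitive polyphenol.

## Compound list

1 | 2,4,6-trimethoxyphenol | COc1cc(OC)c(O)c(OC)c1 | starting material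
2 | 4-fluoro-2,6-dimethoxybenzaldehyde | COc1cc(F)cc(OC)c1C=O | starting material
3 | 2,6-dimethoxy-4-(2,4,6-trimethoxyphenoxy)benzaldehyde (A–B aldehyde) | COc1cc(OC)c(Oc2cc(OC)c(C=O)c(OC)c2)c(OC)c1 | intermediate
4 | 2,6-dimethoxy-4-(2,4,6-trimethoxyphenoxy)phenyl formate (in-flask species of step 2) | COc1cc(OC)c(Oc2cc(OC)c(OC=O)c(OC)c2)c(OC)c1 | intermediate
5 | 2,6-dimethoxy-4-(2,4,6-trimethoxyphenoxy)phenol (A–B phenol) | COc1cc(OC)c(Oc2cc(OC)c(O)c(OC)c2)c(OC)c1 | intermediate
6 | 3-bromo-4-fluoro-2,6-dimethoxybenzaldehyde | COc1cc(F)c(Br)c(OC)c1C=O | intermediate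
7 | 4-fluoro-2,6-dimethoxy-3-(4,4,5,5-tetramethyl-1,3,2-dioxaborolan-2-yl)benzaldehyde (in-flask species of step 4) | COc1cc(F)c(B2OC(C)(C)C(C)(C)O2)c(OC)c1C=O | intermediate
8 | 4-fluoro-3-hydroxy-2,6-dimethoxybenzaldehyde | COc1cc(F)c(O)c(OC)c1C=O | intermediate
9 | 4-fluoro-2,6-dimethoxy-3-(methoxymethoxy)benzaldehyde (ring C monomer) | COCOc1c(F)cc(OC)c(C=O)c1OC | intermediate
10 | 4-[2,6-dimethoxy-4-(2,4,6-trimethoxyphenoxy)phenoxy]-2,6-dimethoxy-3-(methoxymethoxy)benzaldehyde (A–B–C aldehyde MOM ether) | COc1cc(OC)c(Oc2cc(OC)c(Oc3cc(OC)c(C=O)c(OC)c3OCOC)c(OC)c2)c(OC)c1 | intermediate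
11 | 4-[2,6-dimethoxy-4-(2,4,6-trimethoxyphenoxy)phenoxy]-3-hydroxy-2,6-dimethoxybenzaldehyde (A–B–C hydroxy aldehyde) | COc1cc(OC)c(Oc2cc(OC)c(Oc3cc(OC)c(C=O)c(OC)c3O)c(OC)c2)c(OC)c1 | intermediate
12 | 2,4-difluoro-6-hydroxybenzaldehyde | O=Cc1c(O)cc(F)cc1F | starting material
13 | 2,4-difluoro-6-methoxybenzaldehyde (ring D linchpin) | COc1cc(F)cc(F)c1C=O | intermediate
14 | 4-{6-[2,6-dimethoxy-4-(2,4,6-trimethoxyphenoxy)phenoxy]-3-formyl-2,4-dimethoxyphenoxy}-2-fluoro-6-methoxybenzaldehyde (A–B–C–D tetramer fluoride) | COc1cc(OC)c(Oc2cc(OC)c(Oc3cc(OC)c(C=O)c(OC)c3Oc3cc(OC)c(C=O)c(F)c3)c(OC)c2)c(OC)c1 | intermediate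
15 | 3,4,5-trimethoxyphenol | COc1cc(O)cc(OC)c1OC | starting material
16 | 1,2,3-trimethoxy-5-(methoxymethoxy)benzene | COCOc1cc(OC)c(OC)c(OC)c1 | intermediate
17 | [2,3,4-trimethoxy-6-(methoxymethoxy)phenyl]lithium (in-flask species of step 11) | [Li]c1c(OCOC)cc(OC)c(OC)c1OC | intermediate
18 | dimethyl [2,3,4-trimethoxy-6-(methoxymethoxy)phenyl]boronate (in-flask species of step 11) | COB(OC)c1c(OCOC)cc(OC)c(OC)c1OC | intermediate
19 | 2,3,4-trimethoxy-6-(methoxymethoxy)phenol (ring E monomer) | COCOc1cc(OC)c(OC)c(OC)c1O | intermediate
20 | 2,6-dimethoxy-4-[2,3,4-trimethoxy-6-(methoxymethoxy)phenoxy]benzaldehyde (E–F aldehyde) | COCOc1cc(OC)c(OC)c(OC)c1Oc1cc(OC)c(C=O)c(OC)c1 | intermediate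
21 | 2,6-dimethoxy-4-[2,3,4-trimethoxy-6-(methoxymethoxy)phenoxy]phenyl formate (in-flask species of step 13) | COCOc1cc(OC)c(OC)c(OC)c1Oc1cc(OC)c(OC=O)c(OC)c1 | intermediate
22 | 2,6-dimethoxy-4-[2,3,4-trimethoxy-6-(methoxymethoxy)phenoxy]phenol (E–F phenol) | COCOc1cc(OC)c(OC)c(OC)c1Oc1cc(OC)c(O)c(OC)c1 | intermediate
23 | 4-{2,6-dimethoxy-4-[2,3,4-trimethoxy-6-(methoxymethoxy)phenoxy]phenoxy}-2,6-dimethoxybenzaldehyde (E–F–G aldehyde MOM ether) | COCOc1cc(OC)c(OC)c(OC)c1Oc1cc(OC)c(Oc2cc(OC)c(C=O)c(OC)c2)c(OC)c1 | intermediate
24 | 4-[4-(6-hydroxy-2,3,4-trimethoxyphenoxy)-2,6-dimethoxyphenoxy]-2,6-dimethoxybenzaldehyde (E–F–G hydroxy aldehyde) | Oc1cc(OC)c(OC)c(OC)c1Oc1cc(OC)c(Oc2cc(OC)c(C=O)c(OC)c2)c(OC)c1 | intermediate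
25 | heptamer trialdehyde (formyl at C4 of rings C, D and G; fifteen methyl ethers) | COc1cc(OC)c(Oc2cc(OC)c(Oc3cc(OC)c(C=O)c(OC)c3Oc3cc(OC)c(C=O)c(Oc4cc(OC)c(OC)c(OC)c4Oc4cc(OC)c(Oc5cc(OC)c(C=O)c(OC)c5)c(OC)c4)c3)c(OC)c2)c(OC)c1 | intermediate
26 | heptamer tris-formate (formyloxy at C4 of rings C, D and G; in-flask species of step 17) | COc1cc(OC)c(Oc2cc(OC)c(Oc3cc(OC)c(OC=O)c(OC)c3Oc3cc(OC)c(OC=O)c(Oc4cc(OC)c(OC)c(OC)c4Oc4cc(OC)c(Oc5cc(OC)c(OC=O)c(OC)c5)c(OC)c4)c3)c(OC)c2)c(OC)c1 | intermediate
27 | heptamer triphenol (hydroxyl at C4 of rings C, D and G; fifteen methyl ethers) | COc1cc(OC)c(Oc2cc(OC)c(Oc3cc(OC)c(O)c(OC)c3Oc3cc(OC)c(O)c(Oc4cc(OC)c(OC)c(OC)c4Oc4cc(OC)c(Oc5cc(OC)c(O)c(OC)c5)c(OC)c4)c3)c(OC)c2)c(OC)c1 | intermediate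
28 | CNP0130704.0 (octadecahydroxy heptamer) | Oc1cc(O)c(Oc2cc(O)c(Oc3cc(O)c(O)c(O)c3Oc3cc(O)c(O)c(Oc4cc(O)c(O)c(O)c4Oc4cc(O)c(Oc5cc(O)c(O)c(O)c5)c(O)c4)c3)c(O)c2)c(O)c1 | target

## Step count and risk

Total: 18 steps. Longest linear sequence: 9 steps (2 to 28 through 6, 8, 9, 10, 11, 14, 25 and 27; the branch from 15 through 16, 19, 20, 22, 23, 24, 25 and 27 is equally long).

**Step 17 (key step).**
- What may go wrong: electrophilic oxidation of the most electron-rich rings by peracid may compete before all three formyl groups have rearranged, and incomplete conversion may leave mixed aldehyde–phenol species that are hard to separate.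
- Fallback: stage the oxidations so that the heptamer meets the peracid only once. It sets out from 10 and 23 and returns at 28, at the cost of six further steps.
  - Trimer 10 is oxidised as in step 2 through aryl formate F1 to phenol F2, capped with MeI and K2CO3 as methyl ether F3, and freed from its MOM group with aqueous HCl to give trimer phenol F4.
  - The same three operations convert 23 through aryl formate F5 and phenol F6 into methyl ether F7 and then trimer phenol F8 (identical with A1).
  - F4 displaces the para fluoride of 13 (K2CO3, DMSO) to give tetramer monoaldehyde F9, and F8 displaces its ortho fluoride (Cs2CO3, DMSO) to give heptamer monoaldehyde F10.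
  - A single Dakin oxidation through heptamer mono-formate F11 gives heptamer monophenol F12 (seventeen methyl ethers), which BBr3 converts to 28.

**Step 16.**
- What may go wrong: displacement of the ortho fluoride may be slow because ring D already carries two oxygen donors conjugated with its formyl group. The higher temperature then needed could start ether exchange at the aryloxy groups para to the formyl groups and scramble the chain.
- Fallback: reverse the order at ring D with a differentiated linchpin. It sets out from 24 and 11 and returns at 25.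
  - Phenol 24 displaces the fluoride of 4-bromo-2-fluoro-6-methoxybenzaldehyde F13 (commercial) while that ring is still electron-poor, giving tetramer bromide F14 (rings D to G).
  - The bromide para to the formyl group is then coupled with phenol 11 in an Ullmann ether synthesis (CuI, picolinic acid, K3PO4, DMSO, 90 °C) to give 25.

**Step 6.**
- What may go wrong: substitution may stall because the MOM-oxy group shields the fluoride and the phenoxide is di-ortho-substituted; prolonged heating would then erode the MOM group.
- Fallback: carry the oxygen through as bromine. It sets out from 5 and 6 and returns at 11.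
  - Phenol 5 displaces the fluoride of bromide 6, which is more electrophilic because bromine withdraws inductively and donates little, to give trimer bromide F15.
  - Miyaura borylation to trimer boronate F16 and N-oxide oxidation, as in step 4, then give 11 directly without protection or deprotection.

**Step 18.**
- What may go wrong: cleavage of fifteen ethers may stop at partly methylated mixtures, and the free polyphenol may degrade oxidatively during isolation.
- Fallback: capture and release. It sets out from 27 and returns at 28.
  - The crude demethylation product is not isolated but acetylated at once (Ac2O, pyridine) to the octadecaacetate F17, which is stable and can be purified on silica away from under-demethylated material.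
  - Acid methanolysis (HCl in MeOH, argon) then releases 28.

## Further compounds

F1 | step 17 | A–B–C trimer, ring C formate (formyloxy at C4, MOM-oxy at C6) | COc1cc(OC)c(Oc2cc(OC)c(Oc3cc(OC)c(OC=O)c(OC)c3OCOC)c(OC)c2)c(OC)c1
F2 | step 17 | A–B–C trimer, ring C phenol (hydroxyl at C4, MOM-oxy at C6) | COc1cc(OC)c(Oc2cc(OC)c(Oc3cc(OC)c(O)c(OC)c3OCOC)c(OC)c2)c(OC)c1
F3 | step 17 | A–B–C trimer, ring C 3,4,5-trimethoxy with MOM-oxy at C6 | COc1cc(OC)c(Oc2cc(OC)c(Oc3cc(OC)c(OC)c(OC)c3OCOC)c(OC)c2)c(OC)c1
F4 | step 17 | A–B–C trimer phenol (ring C 3,4,5-trimethoxy, hydroxyl at C6) | COc1cc(OC)c(Oc2cc(OC)c(Oc3cc(OC)c(OC)c(OC)c3O)c(OC)c2)c(OC)c1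
F5 | step 17 | E–F–G trimer, ring G formate (MOM-oxy on ring E) | COCOc1cc(OC)c(OC)c(OC)c1Oc1cc(OC)c(Oc2cc(OC)c(OC=O)c(OC)c2)c(OC)c1
F6 | step 17 | E–F–G trimer, ring G phenol (MOM-oxy on ring E) | COCOc1cc(OC)c(OC)c(OC)c1Oc1cc(OC)c(Oc2cc(OC)c(O)c(OC)c2)c(OC)c1
F7 | step 17 | E–F–G trimer, ring G 3,4,5-trimethoxy (MOM-oxy on ring E) | COCOc1cc(OC)c(OC)c(OC)c1Oc1cc(OC)c(Oc2cc(OC)c(OC)c(OC)c2)c(OC)c1
F8 | step 17 | E–F–G trimer phenol (hydroxyl at C1 of ring E, ring G 3,4,5-trimethoxy) | Oc1cc(OC)c(OC)c(OC)c1Oc1cc(OC)c(Oc2cc(OC)c(OC)c(OC)c2)c(OC)c1
F9 | step 17 | A–B–C–D tetramer monoaldehyde (formyl and ortho fluoride on ring D only) | COc1cc(OC)c(Oc2cc(OC)c(Oc3cc(OC)c(OC)c(OC)c3Oc3cc(OC)c(C=O)c(F)c3)c(OC)c2)c(OC)c1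
F10 | step 17 | heptamer monoaldehyde (formyl at C4 of ring D, seventeen methyl ethers) | COc1cc(OC)c(Oc2cc(OC)c(Oc3cc(OC)c(OC)c(OC)c3Oc3cc(OC)c(C=O)c(Oc4cc(OC)c(OC)c(OC)c4Oc4cc(OC)c(Oc5cc(OC)c(OC)c(OC)c5)c(OC)c4)c3)c(OC)c2)c(OC)c1
F11 | step 17 | heptamer mono-formate (formyloxy at C4 of ring D) | COc1cc(OC)c(Oc2cc(OC)c(Oc3cc(OC)c(OC)c(OC)c3Oc3cc(OC)c(OC=O)c(Oc4cc(OC)c(OC)c(OC)c4Oc4cc(OC)c(Oc5cc(OC)c(OC)c(OC)c5)c(OC)c4)c3)c(OC)c2)c(OC)c1
F12 | step 17 | heptamer monophenol (hydroxyl at C4 of ring D, seventeen methyl ethers) | COc1cc(OC)c(Oc2cc(OC)c(Oc3cc(OC)c(OC)c(OC)c3Oc3cc(OC)c(O)c(Oc4cc(OC)c(OC)c(OC)c4Oc4cc(OC)c(Oc5cc(OC)c(OC)c(OC)c5)c(OC)c4)c3)c(OC)c2)c(OC)c1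
F13 | step 16 | 4-bromo-2-fluoro-6-methoxybenzaldehyde | COc1cc(Br)cc(F)c1C=O
F14 | step 16 | D–E–F–G tetramer bromide (bromide para to the ring D formyl, formyl also on ring G) | COc1cc(Br)cc(Oc2cc(OC)c(OC)c(OC)c2Oc2cc(OC)c(Oc3cc(OC)c(C=O)c(OC)c3)c(OC)c2)c1C=O
F15 | step 6 | A–B–C trimer bromide (bromine at C6 of ring C, formyl at C4) | COc1cc(OC)c(Oc2cc(OC)c(Oc3cc(OC)c(C=O)c(OC)c3Br)c(OC)c2)c(OC)c1
F16 | step 6 | A–B–C trimer pinacol boronate (boron at C6 of ring C, formyl at C4) | COc1cc(OC)c(Oc2cc(OC)c(Oc3cc(OC)c(C=O)c(OC)c3B4OC(C)(C)C(C)(C)O4)c(OC)c2)c(OC)c1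
F17 | step 18 | octadecaacetate of the target | CC(=O)Oc1cc(OC(C)=O)c(Oc2cc(OC(C)=O)c(Oc3cc(OC(C)=O)c(OC(C)=O)c(OC(C)=O)c3Oc3cc(OC(C)=O)c(OC(C)=O)c(Oc4cc(OC(C)=O)c(OC(C)=O)c(OC(C)=O)c4Oc4cc(OC(C)=O)c(Oc5cc(OC(C)=O)c(OC(C)=O)c(OC(C)=O)c5)c(OC(C)=O)c4)c3)c(OC(C)=O)c2)c(OC(C)=O)c1
A1 | alternative 1 | E–F–G trimer phenol (hydroxyl at C1 of ring E) | Oc1cc(OC)c(OC)c(OC)c1Oc1cc(OC)c(Oc2cc(OC)c(OC)c(OC)c2)c(OC)c1
A2 | alternative 1 | racemic 2-[3,5-dimethoxy-4-(3,4,5-trimethoxyphenoxy)phenoxy]-3,4-dimethoxy-4-(1-methoxyethenyl)cyclobut-2-en-1-one | COC(=C)C1(OC)C(OC)=C(Oc2cc(OC)c(Oc3cc(OC)c(OC)c(OC)c3)c(OC)c2)C1=O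
A3 | alternative 2 | dimethyl 2,4,6-trihydroxy-5-(aryloxy)isophthalate with the B-to-G hexamer as aryl group | COC(=O)c1c(O)c(C(=O)OC)c(O)c(Oc2cc(OC)c(Oc3cc(OC)c(OC)c(OC)c3Oc3cc(OC)c(OC)c(Oc4cc(OC)c(OC)c(OC)c4Oc4cc(OC)c(Oc5cc(OC)c(OC)c(OC)c5)c(OC)c4)c3)c(OC)c2)c1O
A4 | alternative 2 | dimethyl 2-(aryloxy)malonate with the B-to-G hexamer as aryl group | COC(=O)C(C(=O)OC)Oc1cc(OC)c(Oc2cc(OC)c(OC)c(OC)c2Oc2cc(OC)c(OC)c(Oc3cc(OC)c(OC)c(OC)c3Oc3cc(OC)c(Oc4cc(OC)c(OC)c(OC)c4)c(OC)c3)c2)c(OC)c1
A5 | alternative 2 | dimethyl 3-oxoglutarate | COC(=O)CC(=O)CC(=O)OC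
A6 | alternative 3 | cyclopentadienylruthenium hexafluorophosphate complex of the permethylated heptamer (metal on ring B) | COc1cc(OC)c(Oc2cc(OC)c(Oc3cc(OC)c(OC)c(OC)c3Oc3cc(OC)c(OC)c(Oc4cc(OC)c(OC)c(OC)c4Oc4cc(OC)c(Oc5cc(OC)c(OC)c(OC)c5)c(OC)c4)c3)c(OC)c2)c(OC)c1.[Ru+2].[cH-]1cccc1.F[P-](F)(F)(F)(F)F
A7 | alternative 3 | cyclopentadienylruthenium hexafluorophosphate complex of 2,5-dichloro-1,3-dimethoxybenzene | COc1cc(Cl)cc(OC)c1Cl.[Ru+2].[cH-]1cccc1.F[P-](F)(F)(F)(F)F
A8 | alternative 3 | C-to-G pentamer phenol (hydroxyl at C1 of ring C, all other oxygens methylated) | Oc1cc(OC)c(OC)c(OC)c1Oc1cc(OC)c(OC)c(Oc2cc(OC)c(OC)c(OC)c2Oc2cc(OC)c(Oc3cc(OC)c(OC)c(OC)c3)c(OC)c2)c1
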